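**Plan**

Target numbering: ring O1–O2–C3(OH)(CH3)–C4(CH3)–C5–C6(CH3); side chain C7–C8(CH3)–C9…C14–C15=C16–Ph.
Retrosynthesis: the (Z)-C15=C16 alkene goes back to the aryl alkyne; then O2–C3 and O1–C6 are cut with loss of O2 and C3 is bonded to C6. This works because hemiketal carbon C3 and peroxide-bearing carbon C6 are 1,4-related through C4–C5 of the 1,2-dioxane, so joining them closes a cyclobutanol (C3–C4–C5–C6).
The cyclobutanol is cut at C3–CH3 (Grignard addition), C11–C12 (copper-catalysed sp3–sp3 coupling), C4–CH3 (hydrazone alkylation) and C6–C3/C6–C5 (cyclopropylide spiroannulation of a citronellal-derived methyl ketone).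
Forward: (R)-citronellal → methyl ketone → cyclobutanone (four-membered ring first) → C4 methylation → tertiary cyclobutanol → ozonolysis and tosylate → coupling with the phenylpentynyl Grignard reagent → O2 ring expansion to the 1,2-dioxane → semi-hydrogenation.
Stereochemistry: C8 from (R)-citronellal; C4 from the SAMP-hydrazone methylation; C3 by thermodynamic (anomeric) hemiketal equilibration; C6 uncontrolled, epimers separated; the (Z)-alkene by syn semi-hydrogenation.

Key step: step 12

Assumption: the quaternary ring carbon (later C6, from compound 6 on) and the carbinol carbon (later C3, from compound 13 on) are carried as epimer mixtures, because both are planarised in step 12; their descriptors are left open in names and SMILES.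

**Route**

Step 1
Reactants: 1 (R)-citronellal [(3R)-3,7-dimethyloct-6-enal]
Product: 2 (4R)-4,8-dimethylnon-7-en-2-ol (C2 epimer mixture)
Conditions: MeMgBr (1.2 equiv), Et2O, 0 °C; then H2O
Reagents that add atoms: methylmagnesium bromide, C[Mg]Br
Why: Grignard 1,2-addition to the aldehyde should be clean; the new carbinol centre is uncontrolled but is removed in step 2, and the (R) centre of citronellal is not touched.

Step 2
Reactants: 2 (4R)-4,8-dimethylnon-7-en-2-ol
Product: 3 (4R)-4,8-dimethylnon-7-en-2-one
Conditions: (n-Pr4N)RuO4 (5 mol%), N-methylmorpholine N-oxide (1.5 equiv), 4 Å molecular sieves, CH2Cl2, rt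
Reagents that add atoms: none
Why: Ley–Griffith oxidation of the secondary alcohol should give the methyl ketone without affecting the trisubstituted alkene or the β-stereocentre.

Step 3
Reactants: 3 (4R)-4,8-dimethylnon-7-en-2-one; 4 cyclopropyldiphenylsulfonium tetrafluoroborate
Product: 7 2-[(2R)-2,6-dimethylhept-5-en-1-yl]-2-methylcyclobutan-1-one (C2 epimer mixture), via sulfonium ylide 5 (not isolated), via oxaspiropentane 6 (not isolated)
Conditions: KOH (powdered), DMSO, rt; then LiBF4 (10 mol%), benzene, rt
Reagents that add atoms: none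
Why: Sulfonium-ylide spiroannulation: the reversibly formed cyclopropylide adds to the ketone and closes to the oxaspiropentane, whose Lewis-acid-induced pinacol-type ring expansion should give the 2,2-disubstituted cyclobutanone, the quaternary centre forming as both epimers without consequence.

Step 4
Reactants: 7 2-[(2R)-2,6-dimethylhept-5-en-1-yl]-2-methylcyclobutan-1-one; 8 (S)-1-amino-2-(methoxymethyl)pyrrolidine (SAMP)
Product: 9 (2S)-N-[(E)-2-[(2R)-2,6-dimethylhept-5-en-1-yl]-2-methylcyclobutylidene]-2-(methoxymethyl)pyrrolidin-1-amine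
Conditions: p-TsOH·H2O (cat.), benzene, reflux, Dean–Stark
Reagents that add atoms: none
Why: Condensation of the strained, electrophilic cyclobutanone with the hydrazine should give the hydrazone with the amino nitrogen anti to the quaternary α-carbon.

Step 5
Reactants: 9 SAMP hydrazone of 7
Product: 11 (2S)-N-[(1E,4R)-2-[(2R)-2,6-dimethylhept-5-en-1-yl]-2,4-dimethylcyclobutylidene]-2-(methoxymethyl)pyrrolidin-1-amine, via lithium azaenolate 10 (not isolated)
Conditions: LiN(i-Pr)2 (1.1 equiv), THF, 0 °C; then MeI, −100 °C → rt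
Reagents that add atoms: iodomethane, CI
Why: Enders SAMP-hydrazone α-alkylation: only the ring CH2 can be deprotonated, and the chelated azaenolate should be methylated on the face away from the methoxymethyl-bearing pyrrolidine, which by the established sense of induction of SAMP (the sense that leads to (R)-2-methylcyclohexanone) sets (R) at C4 in both C6 epimers.

Step 6
Reactants: 11 methylated SAMP hydrazone
Product: 12 (4R)-2-[(2R)-2,6-dimethylhept-5-en-1-yl]-2,4-dimethylcyclobutan-1-one (C2 epimer mixture)
Conditions: sat. aq. (CO2H)2, Et2O, rt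
Reagents that add atoms: water, O
Why: Mild two-phase oxalic acid hydrolysis of the hydrazone should release the ketone without enolising the α-methyl centre or hydrating the alkene, and returns the auxiliary.

Step 7
Reactants: 12 (4R)-2-[(2R)-2,6-dimethylhept-5-en-1-yl]-2,4-dimethylcyclobutan-1-one
Product: 13 (4R)-2-[(2R)-2,6-dimethylhept-5-en-1-yl]-1,2,4-trimethylcyclobutan-1-ol (C1/C2 epimer mixture)
Conditions: MeMgBr (1.5 equiv), Et2O, −78 → 0 °C; then H2O
Reagents that add atoms: methylmagnesium bromide, C[Mg]Br
Why: Grignard addition to the strained cyclobutanone carbonyl should outrun enolisation (which would put a double bond in the four-membered ring), so C4 is kept, and the carbinol centre forms as a mixture that step 12 erases.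

Step 8
Reactants: 13 (4R)-2-[(2R)-2,6-dimethylhept-5-en-1-yl]-1,2,4-trimethylcyclobutan-1-ol
Product: 15 (4R)-2-[(2R)-5-hydroxy-2-methylpentyl]-1,2,4-trimethylcyclobutan-1-ol, via aldehyde 14 (not isolated)
Conditions: O3, CH2Cl2/MeOH, −78 °C; then NaBH4, −78 °C → rt
Reagents that add atoms: ozone, [O-][O+]=O
Why: Ozonolysis of the only alkene with reductive borohydride work-up should cut the chain at C11 and give the primary alcohol, the tertiary cyclobutanol being inert to both reagents.

Step 9
Reactants: 15 (4R)-2-[(2R)-5-hydroxy-2-methylpentyl]-1,2,4-trimethylcyclobutan-1-ol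
Product: 16 (4R)-5-[(3R)-2-hydroxy-1,2,3-trimethylcyclobutyl]-4-methylpentyl 4-methylbenzenesulfonate
Conditions: TsCl (1.1 equiv), Et3N, DMAP (cat.), CH2Cl2, 0 °C
Reagents that add atoms: 4-methylbenzenesulfonyl chloride, Cc1ccc(cc1)S(=O)(=O)Cl
Why: Sulfonylation should be selective for the primary hydroxyl because the tertiary cyclobutanol is too hindered to react with TsCl at 0 °C.

Step 10
Reactants: 17 5-phenylpent-4-yn-1-ol
Product: 18 (5-bromopent-1-yn-1-yl)benzene
Conditions: CBr4, PPh3, CH2Cl2, 0 °C → rt
Reagents that add atoms: carbon tetrabromide, BrC(Br)(Br)Br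
Why: Appel bromination should convert the primary alcohol into the bromide by SN2 displacement of the alkoxyphosphonium ion, leaving the alkyne untouched.

Step 11
Reactants: 16 primary tosylate; 18 (5-bromopent-1-yn-1-yl)benzene
Product: 20 (4R)-1,2,4-trimethyl-2-[(2R)-2-methyl-10-phenyldec-9-yn-1-yl]cyclobutan-1-ol (C1/C2 epimer mixture), via Grignard reagent 19 (not isolated)
Conditions: 18 (3 equiv), Mg turnings, THF, rt; then 16, Li2CuCl4 (5 mol%), THF, −78 °C → rt; then H2O
Reagents that add atoms: none
Why: Copper-catalysed cross-coupling of a primary alkyl Grignard reagent with a primary tosylate should join C11 to C12, the first equivalent of 19 being spent on the tertiary hydroxyl and the internal aryl alkyne being inert to the organomagnesium and to catalytic cuprate at low temperature.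

Step 12
Reactants: 20 (4R)-1,2,4-trimethyl-2-[(2R)-2-methyl-10-phenyldec-9-yn-1-yl]cyclobutan-1-ol; 21 dioxygen
Product: 23 (3S,4R,6S)-3,4,6-trimethyl-6-[(2R)-2-methyl-10-phenyldec-9-yn-1-yl]-1,2-dioxan-3-ol, via hydroperoxy ketone 22 (not isolated)
Conditions: Co(acac)2 (10 mol%), O2 (1 atm), CH2Cl2, rt; SiO2 chromatography to separate the C6 epimers
Reagents that add atoms: none
Why: Under O2 the cyclobutanol should bind to trivalent cobalt as its alkoxide and fragment as an alkoxyl radical; β-scission of the strained C3–C6 bond gives the C3 methyl ketone and the tertiary C6 radical, which captures O2 (C6–O1), and the peroxyl radical is reduced to hydroperoxide 22 within the divalent/trivalent cobalt cycle. This is the known cobalt- or manganese-acetylacetonate-catalysed aerobic ring expansion of cyclobutanols to 1,2-dioxan-3-ols. The one new ring, the 1,2-dioxane, closes by 6-exo-trig addition of the hydroperoxide oxygen to the C3 carbonyl (O2–C3). C3 is set thermodynamically through ring–chain equilibration, the (3S) hemiketal having the anomerically favoured axial hydroxyl with the C3 and C4 methyl groups and the side chain equatorial; C6 forms at a planar radical without facial control, so the (6S) product is separated from its (6R) epimer; C4 is never planar and stays (R). The selectivity needed is cleavage of C3–C6 over C3–C4, secured by release of a tertiary rather than a secondary radical, and the aryl alkyne is carried because it is far less prone than a styrene to peroxyl-radical addition.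

Step 13
Reactants: 23 (3S,4R,6S)-3,4,6-trimethyl-6-[(2R)-2-methyl-10-phenyldec-9-yn-1-yl]-1,2-dioxan-3-ol
Product: 24 (3S,4R,6S)-3,4,6-trimethyl-6-[(2R,9Z)-2-methyl-10-phenyldec-9-en-1-yl]-1,2-dioxan-3-ol
Conditions: H2 (1 atm), Pd/CaCO3 poisoned with Pb(OAc)2 (Lindlar catalyst), quinoline, EtOAc, 0 °C → rt, stopped after one equivalent of H2
Reagents that add atoms: none
Why: Lindlar semi-hydrogenation should deliver H2 syn to give the (Z)-styrene, the alkyne binding to the poisoned palladium surface far more strongly than the hindered di-tertiary peroxide, whose O–O bond should therefore survive.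

**Compound list**

1 | (R)-citronellal, (3R)-3,7-dimethyloct-6-enal | C[C@H](CCC=C(C)C)CC=O | starting material
2 | (4R)-4,8-dimethylnon-7-en-2-ol (C2 epimers) | C[C@H](CCC=C(C)C)CC(C)O | intermediate
3 | (4R)-4,8-dimethylnon-7-en-2-one | C[C@H](CCC=C(C)C)CC(C)=O | intermediate
4 | cyclopropyldiphenylsulfonium tetrafluoroborate | C1CC1[S+](c1ccccc1)c1ccccc1.F[B-](F)(F)F | starting material
5 | diphenylsulfonium cyclopropylide (not isolated) | [C-]1(CC1)[S+](c1ccccc1)c1ccccc1 | intermediate
6 | 2-[(2R)-2,6-dimethylhept-5-en-1-yl]-2-methyl-1-oxaspiro[2.2]pentane (C2 epimers, not isolated) | C[C@H](CCC=C(C)C)CC1(C)OC12CC2 | intermediate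
7 | 2-[(2R)-2,6-dimethylhept-5-en-1-yl]-2-methylcyclobutan-1-one (C2 epimers) | C[C@H](CCC=C(C)C)CC1(C)CCC1=O | intermediate
8 | (S)-1-amino-2-(methoxymethyl)pyrrolidine (SAMP) | COC[C@@H]1CCCN1N | starting material
9 | (2S)-N-[(E)-2-[(2R)-2,6-dimethylhept-5-en-1-yl]-2-methylcyclobutylidene]-2-(methoxymethyl)pyrrolidin-1-amine | C[C@H](CCC=C(C)C)CC1(C)CC\C1=N/N1CCC[C@H]1COC | intermediate
10 | lithium azaenolate of 9 (not isolated) | C[C@H](CCC=C(C)C)CC1(C)CC=C1N([Li])N1CCC[C@H]1COC | intermediate
11 | (2S)-N-[(1E,4R)-2-[(2R)-2,6-dimethylhept-5-en-1-yl]-2,4-dimethylcyclobutylidene]-2-(methoxymethyl)pyrrolidin-1-amine | C[C@H](CCC=C(C)C)CC1(C)C[C@@H](C)\C1=N/N1CCC[C@H]1COC | intermediate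
12 | (4R)-2-[(2R)-2,6-dimethylhept-5-en-1-yl]-2,4-dimethylcyclobutan-1-one (C2 epimers) | C[C@H](CCC=C(C)C)CC1(C)C[C@@H](C)C1=O | intermediate
13 | (4R)-2-[(2R)-2,6-dimethylhept-5-en-1-yl]-1,2,4-trimethylcyclobutan-1-ol (C1/C2 epimers) | C[C@H](CCC=C(C)C)CC1(C)C[C@@H](C)C1(C)O | intermediate
14 | (4R)-5-[(3R)-2-hydroxy-1,2,3-trimethylcyclobutyl]-4-methylpentanal (not isolated) | C[C@H](CCC=O)CC1(C)C[C@@H](C)C1(C)O | intermediate
15 | (4R)-2-[(2R)-5-hydroxy-2-methylpentyl]-1,2,4-trimethylcyclobutan-1-ol | C[C@H](CCCO)CC1(C)C[C@@H](C)C1(C)O | intermediate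
16 | (4R)-5-[(3R)-2-hydroxy-1,2,3-trimethylcyclobutyl]-4-methylpentyl 4-methylbenzenesulfonate | C[C@H](CCCOS(=O)(=O)c1ccc(C)cc1)CC1(C)C[C@@H](C)C1(C)O | intermediate
17 | 5-phenylpent-4-yn-1-ol | OCCCC#Cc1ccccc1 | starting material
18 | (5-bromopent-1-yn-1-yl)benzene | BrCCCC#Cc1ccccc1 | intermediate
19 | (5-phenylpent-4-yn-1-yl)magnesium bromide (not isolated) | Br[Mg]CCCC#Cc1ccccc1 | intermediate
20 | (4R)-1,2,4-trimethyl-2-[(2R)-2-methyl-10-phenyldec-9-yn-1-yl]cyclobutan-1-ol (C1/C2 epimers) | C[C@H](CCCCCCC#Cc1ccccc1)CC1(C)C[C@@H](C)C1(C)O | intermediate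
21 | dioxygen | O=O | starting material
22 | (3R,7R)-5-hydroperoxy-3,5,7-trimethyl-15-phenylpentadec-14-yn-2-one (C5 epimers, not isolated) | C[C@H](CCCCCCC#Cc1ccccc1)CC(C)(OO)C[C@@H](C)C(C)=O | intermediate
23 | (3S,4R,6S)-3,4,6-trimethyl-6-[(2R)-2-methyl-10-phenyldec-9-yn-1-yl]-1,2-dioxan-3-ol | C[C@H](CCCCCCC#Cc1ccccc1)C[C@@]1(C)C[C@@H](C)[C@@](C)(O)OO1 | intermediate
24 | (3S,4R,6S)-3,4,6-trimethyl-6-[(2R,9Z)-2-methyl-10-phenyldec-9-en-1-yl]-1,2-dioxan-3-ol | C[C@H](CCCCCC/C=C\c1ccccc1)C[C@@]1(C)C[C@@H](C)[C@@](C)(O)OO1 | target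

**Step count and risks**

Total step count: 13. Longest linear sequence: 12 steps (steps 1–9 and 11–13 from 1; step 10 is a one-step branch from 17).

Steps most likely to fail:

1. Step 12. What may go wrong: the cobalt redox couple may cleave the O–O bond of hydroperoxide 22 before it cyclises, or peroxyl radicals may be diverted into chain oxidation of the substrate, so that material is lost after the ring has opened. Fallback (sets out from 20, returns at 23): C–C cleavage and O–O formation are separated. Silver-catalysed radical ring-opening chlorination of 20 (AgNO3 cat., K2S2O8, N-chlorosuccinimide, CH2Cl2/H2O, rt), which uses the same β-scission toward the tertiary radical, should give the γ-chloro ketone (3R,7R)-5-chloro-3,5,7-trimethyl-15-phenylpentadec-14-yn-2-one F1. Silver-assisted perhydrolysis of the tertiary chloride (AgOSO2CF3, ethereal H2O2, Et2O, 0 °C) then gives hydroperoxy ketone 22, which closes to the dioxanol; after the same separation of C6 epimers the route is rejoined at 23.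

2. Step 13. What may go wrong: hydrogenolysis of the peroxide O–O bond on palladium (directly or through the open-chain hydroperoxide tautomer), over-reduction, or Z to E isomerisation. Fallback (sets out from 20, returns at 24): the semi-hydrogenation is moved ahead of the peroxide. The same poisoned Pd/CaCO3–Pb(OAc)2/quinoline/H2 conditions applied to 20 should give (4R)-1,2,4-trimethyl-2-[(2R,9Z)-2-methyl-10-phenyldec-9-en-1-yl]cyclobutan-1-ol F2. The Co(acac)2/O2 ring expansion is then run on F2 at high dilution, passing through the (Z)-hydroperoxy ketone (3R,7R,14Z)-5-hydroperoxy-3,5,7-trimethyl-15-phenylpentadec-14-en-2-one F3, and gives 24 directly after separation of the C6 epimer.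

3. Step 5. What may go wrong: poor facial selectivity or sluggish metalation, because the hydrazone sits on a cyclobutanone flanked by a quaternary carbon present as two epimers (matched and mismatched pairs with the auxiliary). Fallback (sets out from 7, returns at 23): reagent control at C4 is given up and the stereoisomers are separated at the end.
   - Ketone 7 is methylated through its lithium enolate (LiN(i-Pr)2, THF, −78 °C; MeI) to 2-[(2R)-2,6-dimethylhept-5-en-1-yl]-2,4-dimethylcyclobutan-1-one as a C4 epimer mixture F4.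
   - F4 is taken through the conditions of steps 7–9, 11 and 12: MeMgBr addition to the C4-epimeric cyclobutanol F5, ozonolysis with NaBH4 work-up through the aldehyde F6 to the diol F7, tosylation to the tosylate F8, copper-catalysed coupling with 19 to the alkynyl cyclobutanol F9, and cobalt/O2 ring expansion through the hydroperoxy ketone F10.
   - The four dioxanols (C4 × C6; all are diastereomers because C8 is fixed) are separated by preparative HPLC to return 23.

Further compounds
F1 | step 12 | (3R,7R)-5-chloro-3,5,7-trimethyl-15-phenylpentadec-14-yn-2-one (C5 epimers) | C[C@H](CCCCCCC#Cc1ccccc1)CC(C)(Cl)C[C@@H](C)C(C)=O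
F2 | step 13 | (4R)-1,2,4-trimethyl-2-[(2R,9Z)-2-methyl-10-phenyldec-9-en-1-yl]cyclobutan-1-ol (C1/C2 epimers) | C[C@H](CCCCCC/C=C\c1ccccc1)CC1(C)C[C@@H](C)C1(C)O
F3 | step 13 | (3R,7R,14Z)-5-hydroperoxy-3,5,7-trimethyl-15-phenylpentadec-14-en-2-one (C5 epimers) | C[C@H](CCCCCC/C=C\c1ccccc1)CC(C)(OO)C[C@@H](C)C(C)=O
F4 | step 5 | 2-[(2R)-2,6-dimethylhept-5-en-1-yl]-2,4-dimethylcyclobutan-1-one (C2/C4 epimers) | C[C@H](CCC=C(C)C)CC1(C)CC(C)C1=O
F5 | step 5 | 2-[(2R)-2,6-dimethylhept-5-en-1-yl]-1,2,4-trimethylcyclobutan-1-ol (ring epimers) | C[C@H](CCC=C(C)C)CC1(C)CC(C)C1(C)O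
F6 | step 5 | (4R)-5-(2-hydroxy-1,2,3-trimethylcyclobutyl)-4-methylpentanal (ring epimers) | C[C@H](CCC=O)CC1(C)CC(C)C1(C)O
F7 | step 5 | 2-[(2R)-5-hydroxy-2-methylpentyl]-1,2,4-trimethylcyclobutan-1-ol (ring epimers) | C[C@H](CCCO)CC1(C)CC(C)C1(C)O
F8 | step 5 | (4R)-5-(2-hydroxy-1,2,3-trimethylcyclobutyl)-4-methylpentyl 4-methylbenzenesulfonate (ring epimers) | C[C@H](CCCOS(=O)(=O)c1ccc(C)cc1)CC1(C)CC(C)C1(C)O
F9 | step 5 | 1,2,4-trimethyl-2-[(2R)-2-methyl-10-phenyldec-9-yn-1-yl]cyclobutan-1-ol (ring epimers) | C[C@H](CCCCCCC#Cc1ccccc1)CC1(C)CC(C)C1(C)O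
F10 | step 5 | (7R)-5-hydroperoxy-3,5,7-trimethyl-15-phenylpentadec-14-yn-2-one (C3/C5 epimers) | C[C@H](CCCCCCC#Cc1ccccc1)CC(C)(OO)CC(C)C(C)=O
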